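**Plan**

- Cuts: the two ring B allyl ethers; C6–CH2 and CH2–C(=O) of the 3-methyl-2-oxobutyl chain (one iminium carbon plus the acyl group of 2-methylpropanal); O1–C8a, C4a–C4 and O1–C2 of ring C; then C3–CH2 (prenyl), the enol O–CH3 bond and C4–C3 (carbonate carbon) of the acid partner.
- Enabling feature: on ring A, O1–C8a and C4a–C4 sit on neighbouring carbons, with the acyl-bearing C4a directly beside the oxygenated C5. A 3-alkoxybenzyne leaves exactly this 1,2-pattern when it inserts into the C–O bond of a carboxylic acid.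
- Forward: ring A (from 5-methoxyresorcinol) becomes an o-silylaryl triflate and ring B (from 2,4-dihydroxyacetophenone) becomes a β-methoxy-α-prenylacrylic acid. Ring C closes in one operation when they meet. The C6 chain is then added through an o-quinone methide, and deallylation finishes the route.
- Stereochemistry: the target has no stereocentre. The racemic α-carbon of the β-keto ester and the enol ether geometry are both erased before or during ring closure.

Key step: step 11

Assumption: enol ether 17 and acid 18 are drawn as the E isomers (methoxy trans to the carboxyl carbon); the Z isomers or a mixture would serve equally, because this geometry disappears when ring C closes.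

**Route**

Step 1
Reactants: 1 5-methoxybenzene-1,3-diol
Product: 2 1-methoxy-3,5-bis(methoxymethoxy)benzene
Conditions: MOMCl (2.6 equiv), iPr2NEt (3.5 equiv), CH2Cl2, 0 °C to rt
Reagents that add atoms: chloromethyl methyl ether, COCCl
Why: Williamson-type O-alkylation of both phenols with the reactive chloromethyl ether should be clean and installs the two groups that direct the metalation of step 2.

Step 2
Reactants: 2 1-methoxy-3,5-bis(methoxymethoxy)benzene
Product: 4 2-bromo-5-methoxy-1,3-bis(methoxymethoxy)benzene, via aryllithium 3 (not isolated)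
Conditions: n-BuLi (1.15 equiv), THF, 0 °C; then BrCl2C–CCl2Br (1.2 equiv), −78 °C to rt
Reagents that add atoms: 1,2-dibromo-1,1,2,2-tetrachloroethane, BrC(Cl)(Cl)C(Cl)(Cl)Br
Why: Directed ortho-metalation should occur at the one carbon flanked by two chelating MOM-oxy groups (methoxy is the weaker director), and the aryllithium is brominated by halogen transfer from the polyhalide.

Step 3
Reactants: 4 2-bromo-5-methoxy-1,3-bis(methoxymethoxy)benzene
Product: 5 2-bromo-5-methoxybenzene-1,3-diol
Conditions: conc. HCl (cat.), MeOH, 50 °C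
Reagents that add atoms: none
Why: Acid-catalysed transacetalisation to methanol frees both phenols while the aryl bromide is inert, and it is placed here so that no acid is needed once the acid-labile aryl–silicon bond exists.

Step 4
Reactants: 5 2-bromo-5-methoxybenzene-1,3-diol
Product: 10 5-methoxy-3-(methoxymethoxy)-2-(trimethylsilyl)phenol, via bis(trimethylsilyl) ether 6 (not isolated), via aryllithium 7 (not isolated), via lithium phenoxide 8 (not isolated), via O-silyl MOM ether 9 (not isolated)
Conditions: HMDS, THF, 65 °C, then evaporate; n-BuLi (1.05 equiv), THF, −78 °C; MOMCl (1.2 equiv), −78 °C to rt; MeOH, K2CO3 (cat.), 0 °C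
Reagents that add atoms: hexamethyldisilazane, C[Si](C)(C)N[Si](C)(C)C; chloromethyl methyl ether, COCCl
Why: Bromine–lithium exchange is followed by a 1,3 O-to-C silyl shift (retro-Brook rearrangement) that puts trimethylsilyl on carbon and desymmetrises the resorcinol by releasing exactly one phenoxide, which is capped by O-alkylation before the remaining labile aryl silyl ether is methanolysed.

Step 5
Reactants: 10 5-methoxy-3-(methoxymethoxy)-2-(trimethylsilyl)phenol
Product: 11 5-methoxy-3-(methoxymethoxy)-2-(trimethylsilyl)phenyl trifluoromethanesulfonate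
Conditions: Tf2O (1.2 equiv), pyridine (3 equiv), CH2Cl2, 0 °C
Reagents that add atoms: trifluoromethanesulfonic anhydride, O=S(=O)(OS(=O)(=O)C(F)(F)F)C(F)(F)F
Why: O-Sulfonylation of the hindered phenol is the standard last step towards o-silylaryl triflates and uses neither strong acid nor fluoride, so the C–Si bond and the MOM ether should survive.

Step 6
Reactants: 12 1-(2,4-dihydroxyphenyl)ethanone
Product: 13 1-[2,4-bis(prop-2-en-1-yloxy)phenyl]ethanone
Conditions: allyl bromide (2.5 equiv), K2CO3 (3 equiv), DMF, 60 °C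
Reagents that add atoms: allyl bromide, C=CCBr
Why: Williamson etherification of both phenols (the hydrogen-bonded one included in warm DMF) gives allyl ethers that tolerate base, fluoride, heat and mild acid and can be removed at the end under neutral conditions.

Step 7
Reactants: 13 1-[2,4-bis(prop-2-en-1-yloxy)phenyl]ethanone
Product: 14 methyl 3-[2,4-bis(prop-2-en-1-yloxy)phenyl]-3-oxopropanoate
Conditions: NaH (3 equiv), (MeO)2CO (5 equiv), THF, reflux; then cold 1 M HCl
Reagents that add atoms: dimethyl carbonate, COC(=O)OC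
Why: Crossed Claisen condensation of the methyl ketone enolate with the non-enolisable carbonate is driven by formation of the stabilised β-keto ester enolate and introduces the carbon that becomes C4.

Step 8
Reactants: 14 methyl 3-[2,4-bis(prop-2-en-1-yloxy)phenyl]-3-oxopropanoate; 15 1-bromo-3-methylbut-2-ene
Product: 16 methyl 2-[2,4-bis(prop-2-en-1-yloxy)benzoyl]-5-methylhex-4-enoate (racemic)
Conditions: K2CO3 (1.5 equiv), acetone, 45 °C
Reagents that add atoms: none
Why: SN2 C-alkylation of the soft potassium β-keto ester enolate by the allylic bromide should give the mono-prenylated product, whose new stereocentre is racemic and is erased in step 9.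

Step 9
Reactants: 16 methyl 2-[2,4-bis(prop-2-en-1-yloxy)benzoyl]-5-methylhex-4-enoate
Product: 17 methyl (2E)-3-[2,4-bis(prop-2-en-1-yloxy)phenyl]-3-methoxy-2-(3-methylbut-2-en-1-yl)prop-2-enoate
Conditions: Me2SO4 (1.5 equiv), Cs2CO3 (2 equiv), DMF, 0 °C to rt
Reagents that add atoms: dimethyl sulfate, COS(=O)(=O)OC
Why: Enolate O-alkylation is expected because the dissociated cesium enolate meets a hard sulfate electrophile in DMF and its α-carbon is fully substituted and shielded, giving the β-methoxyacrylate.

Step 10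
Reactants: 17 methyl (2E)-3-[2,4-bis(prop-2-en-1-yloxy)phenyl]-3-methoxy-2-(3-methylbut-2-en-1-yl)prop-2-enoate
Product: 18 (2E)-3-[2,4-bis(prop-2-en-1-yloxy)phenyl]-3-methoxy-2-(3-methylbut-2-en-1-yl)prop-2-enoic acid
Conditions: LiOH·H2O (6 equiv), THF–MeOH–H2O, 60 °C; then 1 M HCl to pH 4, 0 °C
Reagents that add atoms: lithium hydroxide, [Li+].[OH-]
Why: Saponification of the hindered ester needs warm hydroxide, which the enol ether, the allyl ethers and the prenyl group tolerate, and cold, mild acidification avoids enol ether hydrolysis and decarboxylation.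

Step 11
Reactants: 11 5-methoxy-3-(methoxymethoxy)-2-(trimethylsilyl)phenyl trifluoromethanesulfonate (1.5 equiv); 18 (2E)-3-[2,4-bis(prop-2-en-1-yloxy)phenyl]-3-methoxy-2-(3-methylbut-2-en-1-yl)prop-2-enoic acid
Product: 22 2-[2,4-bis(prop-2-en-1-yloxy)phenyl]-7-methoxy-5-(methoxymethoxy)-3-(3-methylbut-2-en-1-yl)-4H-chromen-4-one, via aryne 19 (not isolated), via aryl cesium ester 20 (not isolated), via cesium acylphenoxide 21 (not isolated)
Conditions: CsF (4 equiv), THF, 125 °C, sealed tube
Reagents that add atoms: none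
Why: CsF strips the trimethylsilyl group from 11 with loss of triflate and releases aryne 19, whose carbon meta to the MOM-oxy substituent (the later C8a) is attacked by the carboxylate of 18; the carbanion of 20 (the later C4a) then takes over the neighbouring acyl group from oxygen through a four-membered array and gives acylphenoxide 21, so that the aryne ends up inserted between the acyl carbon and the oxygen of the acid (O1–C8a and C4a–C4). The closest known reaction type is the fluoride-induced insertion of arynes from o-silylaryl triflates into the C–O bond of carboxylic acids in hot THF, which with alkenoic and alkynoic acids runs on to chromanones and flavones. Ring C closes by 6-endo-trig conjugate addition of the phenoxide oxygen to the methoxy-bearing β-carbon and E1cB loss of methoxide (addition–elimination), forming O1–C2 with the prenyl group already in place on C3. No stereocentre is formed and the enol ether geometry vanishes in the tetrahedral adduct. Two selectivities are needed: attack at the later C8a, secured by the inductively withdrawing MOM-oxy group at the later C5 that stabilises the adjacent carbanion and distorts the aryne, and acyl transfer faster than protonation of that carbanion, favoured by the aprotic medium, the high temperature and the proximity of the ester carbonyl.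

Step 12
Reactants: 22 2-[2,4-bis(prop-2-en-1-yloxy)phenyl]-7-methoxy-5-(methoxymethoxy)-3-(3-methylbut-2-en-1-yl)-4H-chromen-4-one
Product: 23 2-[2,4-bis(prop-2-en-1-yloxy)phenyl]-5-hydroxy-7-methoxy-3-(3-methylbut-2-en-1-yl)-4H-chromen-4-one
Conditions: 3 M aq. HCl, MeOH–THF, 40 °C
Reagents that add atoms: none
Why: Mild acetal hydrolysis should remove the only MOM group, which is activated by the peri carbonyl and gives a hydrogen-bonded phenol, while the allyl ethers, the prenyl group and the chromone are stable.

Step 13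
Reactants: 23 2-[2,4-bis(prop-2-en-1-yloxy)phenyl]-5-hydroxy-7-methoxy-3-(3-methylbut-2-en-1-yl)-4H-chromen-4-one
Product: 24 2-[2,4-bis(prop-2-en-1-yloxy)phenyl]-6-[(dimethylamino)methyl]-5-hydroxy-7-methoxy-3-(3-methylbut-2-en-1-yl)-4H-chromen-4-one
Conditions: CH2=NMe2+ I− (1.3 equiv), K2CO3 (2 equiv), CH2Cl2, rt
Reagents that add atoms: N,N-dimethylmethyleneiminium iodide, C=[N+](C)C.[I-]
Why: Mannich reaction of the potassium phenoxide with the preformed iminium salt should be delivered within the ion pair to C6, the only free carbon ortho to the 5-hydroxyl, while the etherified ring B and the alkenes are not nucleophilic enough to compete.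

Step 14
Reactants: 24 2-[2,4-bis(prop-2-en-1-yloxy)phenyl]-6-[(dimethylamino)methyl]-5-hydroxy-7-methoxy-3-(3-methylbut-2-en-1-yl)-4H-chromen-4-one; 25 2-methylpropanal
Product: 28 2-[2,4-bis(prop-2-en-1-yloxy)phenyl]-5-hydroxy-7-methoxy-6-(3-methyl-2-oxobutyl)-3-(3-methylbut-2-en-1-yl)-4H-chromen-4-one, via ammonium iodide 26 (not isolated), via o-quinone methide 27 (not isolated)
Conditions: MeI (5 equiv), THF, rt, then evaporate; 25 (3 equiv), 3,4,5-trimethylthiazol-3-ium iodide (20 mol %), Cs2CO3 (2.2 equiv), THF, 50 °C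
Reagents that add atoms: none
Why: N-Methylation turns the amine into a leaving group so that carbonate triggers 1,4-elimination to the o-quinone methide, to which the carbene–aldehyde adduct (acyl anion equivalent) adds in a Stetter-type conjugate addition, the known carbene-catalysed nucleophilic acylation of o-quinone methides, with rearomatisation to the 5-phenol and release of the carbene.

Step 15
Reactants: 28 2-[2,4-bis(prop-2-en-1-yloxy)phenyl]-5-hydroxy-7-methoxy-6-(3-methyl-2-oxobutyl)-3-(3-methylbut-2-en-1-yl)-4H-chromen-4-one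
Product: 29 2-(2,4-dihydroxyphenyl)-5-hydroxy-7-methoxy-6-(3-methyl-2-oxobutyl)-3-(3-methylbut-2-en-1-yl)-4H-chromen-4-one
Conditions: Pd(PPh3)4 (5 mol %), morpholine (10 equiv), THF, rt
Reagents that add atoms: none
Why: In this Tsuji–Trost-type allyl transfer zerovalent palladium ionises both aryl allyl ethers to allylpalladium species that morpholine captures, under neutral conditions that leave the prenyl group, the benzylic ketone and the chelated phenol untouched and avoid acid-induced cyclodehydration to a benzofuran.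

**Compound list**

1 | 5-methoxybenzene-1,3-diol | COc1cc(O)cc(O)c1 | starting material
2 | 1-methoxy-3,5-bis(methoxymethoxy)benzene | COCOc1cc(OC)cc(OCOC)c1 | intermediate
3 | [4-methoxy-2,6-bis(methoxymethoxy)phenyl]lithium | COCOc1cc(OC)cc(OCOC)c1[Li] | intermediate
4 | 2-bromo-5-methoxy-1,3-bis(methoxymethoxy)benzene | COCOc1cc(OC)cc(OCOC)c1Br | intermediate
5 | 2-bromo-5-methoxybenzene-1,3-diol | COc1cc(O)c(Br)c(O)c1 | intermediate
6 | 2-bromo-5-methoxy-1,3-bis(trimethylsilyloxy)benzene | COc1cc(O[Si](C)(C)C)c(Br)c(O[Si](C)(C)C)c1 | intermediate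
7 | [4-methoxy-2,6-bis(trimethylsilyloxy)phenyl]lithium | COc1cc(O[Si](C)(C)C)c([Li])c(O[Si](C)(C)C)c1 | intermediate
8 | lithium 5-methoxy-2-(trimethylsilyl)-3-(trimethylsilyloxy)phenolate | [Li+].[O-]c1cc(OC)cc(O[Si](C)(C)C)c1[Si](C)(C)C | intermediate
9 | [4-methoxy-2-(methoxymethoxy)-6-(trimethylsilyloxy)phenyl]trimethylsilane | COCOc1cc(OC)cc(O[Si](C)(C)C)c1[Si](C)(C)C | intermediate
10 | 5-methoxy-3-(methoxymethoxy)-2-(trimethylsilyl)phenol | COCOc1cc(OC)cc(O)c1[Si](C)(C)C | intermediate
11 | 5-methoxy-3-(methoxymethoxy)-2-(trimethylsilyl)phenyl trifluoromethanesulfonate | COCOc1cc(OC)cc(OS(=O)(=O)C(F)(F)F)c1[Si](C)(C)C | intermediate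
12 | 1-(2,4-dihydroxyphenyl)ethanone | CC(=O)c1ccc(O)cc1O | starting material
13 | 1-[2,4-bis(prop-2-en-1-yloxy)phenyl]ethanone | CC(=O)c1ccc(OCC=C)cc1OCC=C | intermediate
14 | methyl 3-[2,4-bis(prop-2-en-1-yloxy)phenyl]-3-oxopropanoate | COC(=O)CC(=O)c1ccc(OCC=C)cc1OCC=C | intermediate
15 | 1-bromo-3-methylbut-2-ene | CC(C)=CCBr | starting material
16 | methyl 2-[2,4-bis(prop-2-en-1-yloxy)benzoyl]-5-methylhex-4-enoate (racemic) | COC(=O)C(CC=C(C)C)C(=O)c1ccc(OCC=C)cc1OCC=C | intermediate
17 | methyl (2E)-3-[2,4-bis(prop-2-en-1-yloxy)phenyl]-3-methoxy-2-(3-methylbut-2-en-1-yl)prop-2-enoate | COC(=O)/C(CC=C(C)C)=C(/OC)c1ccc(OCC=C)cc1OCC=C | intermediate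
18 | (2E)-3-[2,4-bis(prop-2-en-1-yloxy)phenyl]-3-methoxy-2-(3-methylbut-2-en-1-yl)prop-2-enoic acid | OC(=O)/C(CC=C(C)C)=C(/OC)c1ccc(OCC=C)cc1OCC=C | intermediate
19 | 1,2-didehydro-5-methoxy-3-(methoxymethoxy)benzene | COCOC1=CC(OC)=CC#C1 | intermediate
20 | [2-({(2E)-3-[2,4-bis(prop-2-en-1-yloxy)phenyl]-3-methoxy-2-(3-methylbut-2-en-1-yl)prop-2-enoyl}oxy)-4-methoxy-6-(methoxymethoxy)phenyl]cesium | [Cs]c1c(OCOC)cc(OC)cc1OC(=O)/C(CC=C(C)C)=C(/OC)c1ccc(OCC=C)cc1OCC=C | intermediate
21 | cesium 2-{(2E)-3-[2,4-bis(prop-2-en-1-yloxy)phenyl]-3-methoxy-2-(3-methylbut-2-en-1-yl)prop-2-enoyl}-5-methoxy-3-(methoxymethoxy)phenolate | [Cs+].[O-]c1cc(OC)cc(OCOC)c1C(=O)/C(CC=C(C)C)=C(/OC)c1ccc(OCC=C)cc1OCC=C | intermediate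
22 | 2-[2,4-bis(prop-2-en-1-yloxy)phenyl]-7-methoxy-5-(methoxymethoxy)-3-(3-methylbut-2-en-1-yl)-4H-chromen-4-one | COCOc1cc(OC)cc2oc(-c3ccc(OCC=C)cc3OCC=C)c(CC=C(C)C)c(=O)c12 | intermediate
23 | 2-[2,4-bis(prop-2-en-1-yloxy)phenyl]-5-hydroxy-7-methoxy-3-(3-methylbut-2-en-1-yl)-4H-chromen-4-one | COc1cc(O)c2c(=O)c(CC=C(C)C)c(-c3ccc(OCC=C)cc3OCC=C)oc2c1 | intermediate
24 | 2-[2,4-bis(prop-2-en-1-yloxy)phenyl]-6-[(dimethylamino)methyl]-5-hydroxy-7-methoxy-3-(3-methylbut-2-en-1-yl)-4H-chromen-4-one | COc1cc2oc(-c3ccc(OCC=C)cc3OCC=C)c(CC=C(C)C)c(=O)c2c(O)c1CN(C)C | intermediate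
25 | 2-methylpropanal | CC(C)C=O | starting material
26 | {2-[2,4-bis(prop-2-en-1-yloxy)phenyl]-5-hydroxy-7-methoxy-3-(3-methylbut-2-en-1-yl)-4-oxo-4H-chromen-6-yl}-N,N,N-trimethylmethanaminium iodide | COc1cc2oc(-c3ccc(OCC=C)cc3OCC=C)c(CC=C(C)C)c(=O)c2c(O)c1C[N+](C)(C)C.[I-] | intermediate
27 | 2-[2,4-bis(prop-2-en-1-yloxy)phenyl]-7-methoxy-6-methylidene-3-(3-methylbut-2-en-1-yl)-4H-chromene-4,5(6H)-dione | C=C1C(OC)=CC2=C(C1=O)C(=O)C(CC=C(C)C)=C(c1ccc(OCC=C)cc1OCC=C)O2 | intermediate
28 | 2-[2,4-bis(prop-2-en-1-yloxy)phenyl]-5-hydroxy-7-methoxy-6-(3-methyl-2-oxobutyl)-3-(3-methylbut-2-en-1-yl)-4H-chromen-4-one | COc1cc2oc(-c3ccc(OCC=C)cc3OCC=C)c(CC=C(C)C)c(=O)c2c(O)c1CC(=O)C(C)C | intermediate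
29 | 2-(2,4-dihydroxyphenyl)-5-hydroxy-7-methoxy-6-(3-methyl-2-oxobutyl)-3-(3-methylbut-2-en-1-yl)-4H-chromen-4-one | COc1cc2oc(-c3ccc(O)cc3O)c(CC=C(C)C)c(=O)c2c(O)c1CC(=O)C(C)C | target

**Step count and risks**

Total: 15 steps. Longest linear sequence: 10 steps (steps 1–5 then 11–15; the acid branch, steps 6–10 then 11–15, is equally long).

Step 11. The carbanion of 20 may pick up a proton before the acyl shift, which would end in O-arylation of the acid and not in insertion. The aryne may also be consumed by ene-type reactions with the alkenes, or methoxide displacement may stall at the open acylphenol. The fallback sets out from acid 18 and bis-MOM ether 2 and comes back at 23. Acid 18 is coupled with N,O-dimethylhydroxylamine hydrochloride (EDC·HCl, iPr2NEt, CH2Cl2) to the N-methoxy-N-methylamide F1. Aryllithium 3, made from 2 as in step 2, is added to it at −78 °C to give the aryl ketone F2. Methanolic HCl then removes both MOM groups, and either of the two equivalent ortho-phenols displaces methoxide to close ring C, giving 23 directly, so that step 12 is not needed.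

Step 13. Aminomethylation may lose regiocontrol and occur para to the phenol at C8, or the hydrogen-bonded phenol may react too slowly. The fallback sets out from 23 and comes back at 28, replacing steps 13 and 14 by an oxygen-to-ortho-carbon delivery. 3-Methyl-1-(methylsulfanyl)butan-2-one F3 is made from 1-bromo-3-methylbutan-2-one and NaSMe and converted into its S-chlorosulfonium salt with N-chlorosuccinimide in CH2Cl2 at −70 °C. Phenol 23 and then Et3N are added; the aryloxysulfonium ylide undergoes a [2,3]-sigmatropic (Sommelet–Hauser-type) shift that can reach only C6 and gives the α-(methylsulfanyl) ketone F4. Reductive C–S cleavage with Zn in AcOH then gives 28.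

Step 14. The quinone methide may oligomerise or be captured irreversibly by the carbene, and acyloin self-condensation of the aldehyde may outrun the conjugate addition. The fallback sets out from Mannich base 24 and comes back at 28. After quaternisation to 26 as before, the salt is heated with 2-methyl-1-nitropropane and DBU in MeCN, so that the nitronate adds to the quinone methide in a Michael reaction and gives the secondary nitro compound F5. A Nef reaction (aqueous TiCl3, NH4OAc buffer) then converts the nitro group into the ketone of 28.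

**Further compounds**

F1 | step 11 | (2E)-3-[2,4-bis(prop-2-en-1-yloxy)phenyl]-N,3-dimethoxy-N-methyl-2-(3-methylbut-2-en-1-yl)prop-2-enamide | CON(C)C(=O)/C(CC=C(C)C)=C(/OC)c1ccc(OCC=C)cc1OCC=C
F2 | step 11 | (2E)-3-[2,4-bis(prop-2-en-1-yloxy)phenyl]-3-methoxy-1-[4-methoxy-2,6-bis(methoxymethoxy)phenyl]-2-(3-methylbut-2-en-1-yl)prop-2-en-1-one | COCOc1cc(OC)cc(OCOC)c1C(=O)/C(CC=C(C)C)=C(/OC)c1ccc(OCC=C)cc1OCC=C
F3 | step 13 | 3-methyl-1-(methylsulfanyl)butan-2-one | CSCC(=O)C(C)C
F4 | step 13 | 2-[2,4-bis(prop-2-en-1-yloxy)phenyl]-5-hydroxy-7-methoxy-6-[3-methyl-1-(methylsulfanyl)-2-oxobutyl]-3-(3-methylbut-2-en-1-yl)-4H-chromen-4-one (racemic) | COc1cc2oc(-c3ccc(OCC=C)cc3OCC=C)c(CC=C(C)C)c(=O)c2c(O)c1C(SC)C(=O)C(C)C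
F5 | step 14 | 2-[2,4-bis(prop-2-en-1-yloxy)phenyl]-5-hydroxy-7-methoxy-6-(3-methyl-2-nitrobutyl)-3-(3-methylbut-2-en-1-yl)-4H-chromen-4-one (racemic) | COc1cc2oc(-c3ccc(OCC=C)cc3OCC=C)c(CC=C(C)C)c(=O)c2c(O)c1CC(C(C)C)[N+](=O)[O-]
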